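The earlier runs and the new flask are calculated for substances that don't exist, and the scatter is random.

D is the species we count, since D + E → L turns it into L. Neither Q nor G was read, and the flask below has to be reckoned from the west and north-east runs.

in all of them: D 10 mM

|  | E | J | remark | time |
|---|---|---|---|---|
| west | 8 mM | 18 mM | run made earlier |  |
| north-east | 18 mM | 18 mM | run made earlier |  |
| flask | 12.0 mM | 18.0 mM |  | 2.5 h |

| run | time / h | L / % | D / % |
|---|---|---|---|
| west | 0.250 | 0 | 98 |
| west | 0.333 | 4 | 97 |
| west | 0.500 | 6 | 100 |
| west | 0.833 | 5 | 96 |
| west | 1.33 | 7 | 92 |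
| west | 2.00 | 14 | 91 |
| west | 3.00 | 15 | 86 |
| north-east | 0.417 | 5 | 94 |
| north-east | 0.833 | 11 | 90 |
| north-east | 1.33 | 17 | 84 |
| north-east | 1.50 | 19 | 81 |
| north-east | 2.00 | 24 | 77 |
| north-east | 2.50 | 29 | 69 |
| north-east | 3.00 | 35 | 70 |

(readings scatter by 2 percentage points)

- amount of L at 2.5 h, in percent of the D charged
- concentration of Q in solution at 2.5 h, in percent of saturation

- J is a solid; its amount is given per volume of the solution
- steps that have been proposed: D + E -> L; D + Q -> G; J <-> Q
- at the start none of J is in solution

Which numbers must we know well for y? The time and the starting c_E are given with the flask. At the last readings, D and L add up to 101% in the west run and 105% in the north-east run, so we read L as reacted D and leave D + Q → G out of the reckoning for y. The rate constant does matter. We work with the fraction of D left, in a pseudo-first-order treatment with E held at its mean. The last L reading gives 7.47 M⁻¹ h⁻¹ in the west run and 8.84 M⁻¹ h⁻¹ in the north-east run. Carried to the flask, these give y of 18.6% and 21.3%. So we pool them into the exposure constant, −ln(fraction of D left) per mean c_E and per hour, 8.42 M⁻¹ h⁻¹, a reading with the scatter of its two readings. With it, our y for the flask is 20.5%. For sat, neither the dissolving rate nor the saturation of Q was read, so we commit to no number.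

The forecast gives 20% and 65%, the latter “little more than a guess”.

The flask gives 20.2% and 13.7%: y agrees, and sat stands 51 percentage points below the forecast.

    D + E → L (k = 8.30 M⁻¹ h⁻¹)
    D + Q → G (k = 31.0 M⁻¹ h⁻¹)
    J ⇌ Q, rate k3*(cs3 - [Q]) while solid is left; crystals form when [Q] > cs3 (solubility = 0.560 mM, k = 0.0820 h⁻¹)

In the flask, D + E → L ran throughout the 2.5 h, with half of its turnover up to that time done by 1.12 h and E at 83% of its charge at the end, while J fed Q to 0.0768 mM and G reached 0.290% of the D charged; 8.42 M⁻¹ h⁻¹ with the mean of c_E at start and end gives 79.4% of D left, and the flask holds 79%. Read at 10 h, the same flask has E at 57% of its charge, the constant with the same kind of mean gives 45.3% of D left, and the flask holds 46.4%.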